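The route rests on disconnecting C3–C3a of the pyrrole ring. In the benzene ring, C3a lies para to the brominated C6 and next to C7a, which bears nitrogen. An iodine at that carbon of the aniline therefore fixes the regiochemistry and reacts with palladium before bromine does. The precursor is an acyclic push-pull enamino ester with the iodoarene on nitrogen. One catalytic operation bonds its ester-bearing carbon to C3a, closes the ring and delivers the aromatic indole-3-carboxylate with C6–Br intact. Hydrolysis and NBS then exchange the C3 carboxyl for bromine and brominate C2.

Key step: step 2

Remark: the enamino ester is drawn as its hydrogen-bonded Z isomer; any E isomer equilibrates with it through the imine tautomer and leads to the same indole, so the geometry needs no control.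

Step 1
Reactants: 1 5-bromo-2-iodoaniline; 2 ethyl propiolate
Product: 3 ethyl (Z)-3-((5-bromo-2-iodophenyl)amino)acrylate
Conditions: 2 (1.5 equiv), EtOH, reflux, 24–48 h
Reagents that add atoms: none
Why: Aza-Michael (conjugate) addition of the primary arylamine to the activated terminal alkyne should give the vinylogous carbamate, whose Z geometry is favoured by the internal N–H···O=C hydrogen bond and whose nitrogen is too electron-poor to add a second time.

Step 2
Reactants: 3 ethyl (Z)-3-((5-bromo-2-iodophenyl)amino)acrylate
Product: 5 ethyl 6-bromo-1H-indole-3-carboxylate, via ethyl 6-bromo-3H-indole-3-carboxylate 4 (not isolated)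
Conditions: Pd(OAc)2 (5 mol %), PPh3 (10 mol %), NaHCO3 (2.5 equiv), degassed DMF (0.05 M), 90 °C, argon
Reagents that add atoms: none
Why: Zerovalent palladium, generated in the flask from Pd(OAc)2 and PPh3, inserts into the carbon–iodine bond of 3, and the divalent arylpalladium iodide so formed is captured by the electron-rich enamine carbon next to the ester while NaHCO3 removes HI, which gives a six-membered azapalladacycle. Reductive elimination then makes the C3–C3a bond and releases the 3H-indole 4, which tautomerises to the aromatic 1H-indole 5. The nearest established reaction type is the intramolecular Heck-type arylation of 2-haloanilino enones and 2-haloanilino acrylates, which furnishes indoles with a carbonyl group at C3. The pyrrole ring closes in a formal 5-endo-trig mode, made accessible by the palladacycle because no strained syn carbopalladation is needed. No lasting stereocentre arises, since the sp3 carbon C3 of 4 is flattened on tautomerisation and the alkene geometry of 3 is erased at the palladation stage. The one selectivity required is insertion at iodine and not at bromine, which should follow from the weaker bond to iodine, a temperature below that at which PPh3-ligated palladium engages aryl bromides and the fast intramolecular capture, the C6 bromide of the electron-rich product being less reactive still.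

Step 3
Reactants: 5 ethyl 6-bromo-1H-indole-3-carboxylate
Product: 7 6-bromo-1H-indole-3-carboxylic acid, via sodium 6-bromo-1H-indole-3-carboxylate 6 (not isolated)
Conditions: NaOH (5 equiv), EtOH/H2O, reflux; then aq. HCl, 0 °C, to pH 3, filtration
Reagents that add atoms: sodium hydroxide, [Na+].[OH-]
Why: Saponification by acyl–oxygen cleavage is slow but dependable at reflux for the vinylogous carbamate of an indole-3-carboxylate, the aryl bromide is inert to aqueous hydroxide, and cold acidification avoids premature acid-catalysed loss of CO2.

Step 4
Reactants: 7 6-bromo-1H-indole-3-carboxylic acid
Product: 9 2,3,6-tribromo-1H-indole, via 3,6-dibromo-1H-indole 8 (not isolated)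
Conditions: NBS (2.05 equiv, two portions), dry DMF, 0 °C → rt, dark, argon; cold aqueous work-up, rapid purification on base-washed silica
Reagents that add atoms: N-bromosuccinimide, O=C1CCC(=O)N1Br
Why: Electrophilic ipso attack of bromine at the most nucleophilic carbon C3 followed by irreversible loss of CO2 (Hunsdiecker-type halodecarboxylation of an electron-rich heteroaromatic acid) should give 8, whose only free pyrrole position C2 takes the second bromine by electrophilic aromatic substitution, and the opposite order of the two events would lead to the same product.

Compound list
1 | 5-bromo-2-iodoaniline | Nc1cc(Br)ccc1I | starting material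
2 | ethyl propiolate | C#CC(=O)OCC | starting material
3 | ethyl (Z)-3-((5-bromo-2-iodophenyl)amino)acrylate | CCOC(=O)/C=C\Nc1cc(Br)ccc1I | intermediate
4 | ethyl 6-bromo-3H-indole-3-carboxylate (racemic, transient) | CCOC(=O)C1C=Nc2cc(Br)ccc12 | intermediate
5 | ethyl 6-bromo-1H-indole-3-carboxylate | CCOC(=O)c1c[nH]c2cc(Br)ccc12 | intermediate
6 | sodium 6-bromo-1H-indole-3-carboxylate | [Na+].[O-]C(=O)c1c[nH]c2cc(Br)ccc12 | intermediate
7 | 6-bromo-1H-indole-3-carboxylic acid | OC(=O)c1c[nH]c2cc(Br)ccc12 | intermediate
8 | 3,6-dibromo-1H-indole | Brc1ccc2c(Br)c[nH]c2c1 | intermediate
9 | 2,3,6-tribromo-1H-indole | Brc1ccc2c(Br)c(Br)[nH]c2c1 | target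

Total step count: 4. Longest linear sequence: 4 steps (1 → 3 → 5 → 7 → 9).

Steps most likely to fail

Risk 1, step 2.
- **What may go wrong:** loss of discrimination between the two halogens, reductive loss of iodine before the ring closes, or intermolecular coupling.
- **Fallback:** the pyrrole ring is closed at N1–C2 instead of C3–C3a. The detour sets out from 1. Sonogashira coupling at room temperature with trimethylsilylacetylene (PdCl2(PPh3)2, CuI, Et3N) should engage only the iodide and give 5-bromo-2-((trimethylsilyl)ethynyl)aniline F1. K2CO3 in MeOH should remove silicon to give 5-bromo-2-ethynylaniline F2. CuI-catalysed 5-endo-dig hydroamination in DMF at 100 °C should then give 6-bromo-1H-indole F3. One equivalent of NBS in DMF at 0 °C should convert it into 8, where the detour comes back to the route, and the second equivalent finishes as in step 4.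

Risk 2, step 4.
- **What may go wrong:** hydrolytic over-oxidation of the pyrrole ring by traces of water, bromination running on into the benzene ring, incomplete loss of CO2, or decomposition of the light- and acid-sensitive product during isolation.
- **Fallback:** loss of CO2 and halogenation are separated. The detour sets out from 7. Acid-catalysed protodecarboxylation through C3 protonation (dilute HCl, aqueous dioxane, 80 °C) should give 6-bromo-1H-indole F4, the same compound as F3. This is then brominated at its two free pyrrole C–H positions with NBS adsorbed on silica gel in CH2Cl2 at room temperature (two equivalents). The detour comes back at 8 on the way to 9.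

Risk 3, step 1.
- **What may go wrong:** sluggish addition, because nitrogen is deactivated by two halogens and shielded by the ortho iodine, so that oligomerisation of the alkynoate competes.
- **Fallback:** the alkyne hydroamination is replaced by an acid-promoted transamination. The detour sets out from 1 and comes back at 3. Commercial ethyl (E)-3-(dimethylamino)acrylate (CCOC(=O)/C=C/N(C)C) in AcOH at 25–60 °C reacts by addition–elimination through its C-protonated iminium form. That form is far more electrophilic than the alkynoate, so it should give 3 with expulsion of dimethylamine. This detour makes no compound outside the list (F0).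

Further compounds
F1 | step 2 | 5-bromo-2-((trimethylsilyl)ethynyl)aniline | C[Si](C)(C)C#Cc1ccc(Br)cc1N
F2 | step 2 | 5-bromo-2-ethynylaniline | C#Cc1ccc(Br)cc1N
F3 | step 2 | 6-bromo-1H-indole | Brc1ccc2cc[nH]c2c1
F4 | step 4 | 6-bromo-1H-indole | Brc1ccc2cc[nH]c2c1
F0 | step 1 | none | none
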